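## Retrosynthetic overview

- The CH2 bridge is cut last: C1' of the ring B triketone 11 adds to the ortho-quinone methide released from the chromene Mannich base 20.
- The strategy rests on ring B, the cyclohexadienone C1'–C6' with quaternary C3' between the oxygenated carbons C2' and C4'. It is the carbon-closed isomer of a 3-acetyl-4-methoxy-6-alkyl-2-pyranone, with the C3'–C4' bond standing where the lactone O–C(=O) bond was.
- Pyranone 8 comes from 4-methoxy-6-methyl-2-pyranone. C3 is brominated first, because N-bromosuccinimide would attack the geranyl alkenes later; then geranylation and methylation of the 6-methyl group, then a Stille acetylation.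
- The chromene comes from hexanoylphloroglucinol. The para hydroxyl is masked as its methoxymethyl ether so that the pyran ring must close through the oxygen ortho to the acyl group.
- Ring order: the 2-pyranone and the benzene ring are bought; ring B is closed in step 5, the pyran ring of the chromene in step 9.

Key step: step 5

Assumptions:
- Compounds 10, 11 and 22 are vinylogous acids and are written as one tautomer each; the spatial arrangement at C3' is the same in all of them.
- The sense of induction of the new cyclization cannot be fixed in advance; the route is written for the catalyst enantiomer that leads to (R)-10.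

## Route

Step 1
Reactants: 1 4-methoxy-6-methyl-2H-pyran-2-one
Product: 2 3-bromo-4-methoxy-6-methyl-2H-pyran-2-one
Conditions: N-bromosuccinimide, MeCN, rt, dark
Reagents that add atoms: N-bromosuccinimide O=C1CCC(=O)N1Br
Why: Electrophilic bromination at C3, the enol-ether β-carbon that is also α to the lactone carbonyl and the most nucleophilic ring position; it is placed first because the reagent would not spare the trisubstituted alkenes of the geranyl chain.

Step 2
Reactants: 2 3-bromo-4-methoxy-6-methyl-2H-pyran-2-one; 3 geranyl bromide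
Product: 4 3-bromo-6-[(3E)-4,8-dimethylnona-3,7-dien-1-yl]-4-methoxy-2H-pyran-2-one
Conditions: LiN(SiMe3)2, THF, DMPU, −78 °C; then 3, −78 to −30 °C
Reagents that add atoms: none
Why: Vinylogous deprotonation of the 6-methyl group gives the extended dienolate, which is alkylated by the allylic bromide at the exocyclic carbon in an SN2 reaction, and the amide base does not exchange the C3 bromide.

Step 3
Reactants: 4 3-bromo-6-[(3E)-4,8-dimethylnona-3,7-dien-1-yl]-4-methoxy-2H-pyran-2-one; 5 iodomethane
Product: 6 racemic 3-bromo-6-[(4E)-5,9-dimethyldeca-4,8-dien-2-yl]-4-methoxy-2H-pyran-2-one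
Conditions: LiN(SiMe3)2, THF, DMPU, −78 °C; then 5, −78 to −40 °C
Reagents that add atoms: none
Why: A second vinylogous deprotonation at the now secondary exocyclic carbon and SN2 methylation install the branch methyl group; the new stereocentre forms as a racemate, which is acceptable because step 5 erases it.

Step 4
Reactants: 6 racemic 3-bromo-6-[(4E)-5,9-dimethyldeca-4,8-dien-2-yl]-4-methoxy-2H-pyran-2-one
Product: 8 racemic 3-acetyl-6-[(4E)-5,9-dimethyldeca-4,8-dien-2-yl]-4-methoxy-2H-pyran-2-one, via enol ether 7 (not isolated)
Conditions: tributyl(1-ethoxyvinyl)stannane, Pd(PPh3)4 (5 mol%), toluene, 100 °C; then 1 M HCl, THF, rt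
Reagents that add atoms: tributyl(1-ethoxyvinyl)stannane CCCC[Sn](CCCC)(CCCC)C(=C)OCC; water O
Why: Stille coupling of the 3-bromopyranone (oxidative addition of zerovalent palladium into C3–Br, transmetalation, reductive elimination) tolerates the diene, and dilute acid then hydrolyses only the simple enol ether 7 to the methyl ketone while the vinylogous 4-methoxy ester survives.

Step 5
Reactants: 8 racemic 3-acetyl-6-[(4E)-5,9-dimethyldeca-4,8-dien-2-yl]-4-methoxy-2H-pyran-2-one
Product: 10 (6R)-2-acetyl-5-hydroxy-3-methoxy-6-methyl-6-[(2E)-3,7-dimethylocta-2,6-dien-1-yl]cyclohexa-2,4-dien-1-one, via acylketene 9 (not isolated)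
Conditions: hν (340 nm LED), HyperBTM [cis-3-isopropyl-2-phenyl-3,4-dihydro-2H-pyrimido[2,1-b]benzothiazole] (20 mol%, using the enantiomer that gives (R)-10), iPr2NEt (1.2 equiv), PhCO2H (10 mol%), toluene (0.01 M), −20 °C; then aq. citric acid
Reagents that add atoms: none
Why: Proposed new method: light drives the six-electron electrocyclic cleavage of the O1–C2 lactone bond of 8 to the cis-dienyl acylketene 9, the nucleophilic isothiourea adds to the ketene carbon to give an acyl ammonium ion, and the amine/ammonium benzoate pair moves the proton of the side-chain CH so that the ketone becomes its cross-conjugated enolate, whose carbon is then acylated with release of the catalyst. The closest known reactions are the photochemical opening of 2-pyranones to ketenes that nucleophiles trap, the thermal 6π closure of dienyl ketenes to cyclohexa-2,4-dienones, and the isothiourea-catalysed enantioselective C-acylation of enolates (Steglich-type acyl transfer) that builds quaternary carbons. Ring B closes by a 6-(enolendo)-exo-trig Claisen-type attack of the enolate carbon (future C3') on the acyl ammonium carbon (future C4'), which forms the C3'–C4' bond. The stereocentre of racemic 8 is lost in the planar enolate and C3' is set by the catalyst: the S···O contact holds the acyl ammonium group coplanar with the isothiourea, its phenyl group shields one face, and the tethered enolate must wrap onto the open face with the methyl group, not the geranyl methylene, turned toward the catalyst. The step needs carbon closure to win over oxygen reclosure and the catalysed path to win over the racemic 6π closure of the free dienol ketene: oxygen reclosure only returns 8, which is excited again, whereas the dienone with quaternary C3' can neither aromatize nor revert thermally, and the free ketene should be too short-lived at −20 °C to enolize without the catalyst-bound, base-assisted path. The amine also keeps the isothiourea free of the acidic product, and 340 nm light should be absorbed by the acetylpyranone but hardly by the catalyst.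

Step 6
Reactants: 10 (6R)-2-acetyl-5-hydroxy-3-methoxy-6-methyl-6-[(2E)-3,7-dimethylocta-2,6-dien-1-yl]cyclohexa-2,4-dien-1-one
Product: 11 (4R)-2-acetyl-3,5-dihydroxy-4-methyl-4-[(2E)-3,7-dimethylocta-2,6-dien-1-yl]cyclohexa-2,5-dien-1-one
Conditions: 1 M HCl (aq.), THF, rt
Reagents that add atoms: water O
Why: Acid-catalysed hydrolysis of the vinylogous methyl ester by addition of water at C6' and loss of methanol is fast because C6' is the β-carbon of a 2-acyl enone, while the trisubstituted alkenes and the non-enolizable quaternary C3' centre should be untouched by dilute acid at room temperature.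

Step 7
Reactants: 12 phloroglucinol; 13 hexanoyl chloride
Product: 14 1-(2,4,6-trihydroxyphenyl)hexan-1-one
Conditions: AlCl3 (3 equiv), CH2Cl2/MeNO2, 0 °C to rt
Reagents that add atoms: none
Why: Friedel–Crafts acylation of the symmetric, highly nucleophilic triol stops after one acyl group because the chelated aryl ketone deactivates the ring.

Step 8
Reactants: 14 1-(2,4,6-trihydroxyphenyl)hexan-1-one
Product: 15 1-[2,6-dihydroxy-4-(methoxymethoxy)phenyl]hexan-1-one
Conditions: MOMCl (1.0 equiv), iPr2NEt, CH2Cl2, 0 °C
Reagents that add atoms: chloromethyl methyl ether COCCl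
Why: Selective O-alkylation of the para hydroxyl, the most acidic one and the only one never chelated to the ketone, blocks the oxygen that would otherwise compete in the chromene closure.

Step 9
Reactants: 15 1-[2,6-dihydroxy-4-(methoxymethoxy)phenyl]hexan-1-one; 16 3-methylbut-2-enal
Product: 18 1-[7-hydroxy-5-(methoxymethoxy)-2,2-dimethyl-2H-chromen-8-yl]hexan-1-one, via oxatriene 17 (not isolated)
Conditions: ethylenediammonium diacetate (20 mol%), toluene, reflux (Dean–Stark)
Reagents that add atoms: none
Why: Amine-catalysed Knoevenagel-type condensation of the enal at the ring carbon between OH and OMOM gives the oxatriene 17, which closes by oxa-6π electrocyclization through the only free neighbouring oxygen, the one ortho to the acyl group, and so fixes the 8-acyl chromene pattern.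

Step 10
Reactants: 18 1-[7-hydroxy-5-(methoxymethoxy)-2,2-dimethyl-2H-chromen-8-yl]hexan-1-one
Product: 19 1-(5,7-dihydroxy-2,2-dimethyl-2H-chromen-8-yl)hexan-1-one
Conditions: HCl (cat.), MeOH, 40 °C
Reagents that add atoms: none
Why: Acid-catalysed acetal exchange passes the methoxymethyl group to methanol under conditions that 2,2-dimethylchromenes and chelated aryl ketones tolerate.

Step 11
Reactants: 19 1-(5,7-dihydroxy-2,2-dimethyl-2H-chromen-8-yl)hexan-1-one
Product: 20 1-[5,7-dihydroxy-2,2-dimethyl-6-(morpholin-4-ylmethyl)-2H-chromen-8-yl]hexan-1-one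
Conditions: aq. CH2O (37%), morpholine, EtOH, 0 °C to rt
Reagents that add atoms: formaldehyde C=O; morpholine C1COCCN1
Why: Phenolic Mannich reaction at C6, the only unsubstituted aromatic carbon and one flanked by two hydroxyls, gives a storable precursor of the quinone methide.

Step 12
Reactants: 11 (4R)-2-acetyl-3,5-dihydroxy-4-methyl-4-[(2E)-3,7-dimethylocta-2,6-dien-1-yl]cyclohexa-2,5-dien-1-one; 20 1-[5,7-dihydroxy-2,2-dimethyl-6-(morpholin-4-ylmethyl)-2H-chromen-8-yl]hexan-1-one
Product: 22 1-{6-[((3R)-5-acetyl-2,4-dihydroxy-3-methyl-3-[(2E)-3,7-dimethylocta-2,6-dien-1-yl]-6-oxocyclohexa-1,4-dien-1-yl)methyl]-5,7-dihydroxy-2,2-dimethyl-2H-chromen-8-yl}hexan-1-one, via quinone methide 21 (not isolated)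
Conditions: toluene, 80 °C (20 in slight excess)
Reagents that add atoms: none
Why: Thermal retro-Mannich loss of morpholine, helped by proton transfer from the acidic triketone, gives the ortho-quinone methide 21, and Michael addition of the triketone enolate through C1', its only enolizable ring carbon, forms the methylene bridge without touching the C3' stereocentre.

## Compound list

1 | 4-methoxy-6-methyl-2H-pyran-2-one | COC1=CC(=O)OC(C)=C1 | starting material
2 | 3-bromo-4-methoxy-6-methyl-2H-pyran-2-one | COC1=C(Br)C(=O)OC(C)=C1 | intermediate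
3 | geranyl bromide, (2E)-1-bromo-3,7-dimethylocta-2,6-diene | BrC/C=C(\C)CCC=C(C)C | starting material
4 | 3-bromo-6-[(3E)-4,8-dimethylnona-3,7-dien-1-yl]-4-methoxy-2H-pyran-2-one | COC1=C(Br)C(=O)OC(CC/C=C(\C)CCC=C(C)C)=C1 | intermediate
5 | iodomethane | CI | starting material
6 | racemic 3-bromo-6-[(4E)-5,9-dimethyldeca-4,8-dien-2-yl]-4-methoxy-2H-pyran-2-one | COC1=C(Br)C(=O)OC(C(C)C/C=C(\C)CCC=C(C)C)=C1 | intermediate
7 | racemic 6-[(4E)-5,9-dimethyldeca-4,8-dien-2-yl]-3-(1-ethoxyethenyl)-4-methoxy-2H-pyran-2-one | CCOC(=C)C1=C(OC)C=C(OC1=O)C(C)C/C=C(\C)CCC=C(C)C | intermediate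
8 | racemic 3-acetyl-6-[(4E)-5,9-dimethyldeca-4,8-dien-2-yl]-4-methoxy-2H-pyran-2-one | CC(=O)C1=C(OC)C=C(OC1=O)C(C)C/C=C(\C)CCC=C(C)C | intermediate
9 | racemic (3E,8E)-2-acetyl-3-methoxy-6,9,13-trimethyltetradeca-1,3,8,12-tetraene-1,5-dione (acylketene, ketene carbon and ketone cis across C3=C4) | O=C=C(C(C)=O)/C(OC)=C\C(=O)C(C)C/C=C(\C)CCC=C(C)C | intermediate
10 | (6R)-2-acetyl-5-hydroxy-3-methoxy-6-methyl-6-[(2E)-3,7-dimethylocta-2,6-dien-1-yl]cyclohexa-2,4-dien-1-one | C1=C(O)[C@@](C)(C/C=C(\C)CCC=C(C)C)C(=O)C(C(C)=O)=C1OC | intermediate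
11 | (4R)-2-acetyl-3,5-dihydroxy-4-methyl-4-[(2E)-3,7-dimethylocta-2,6-dien-1-yl]cyclohexa-2,5-dien-1-one | C1=C(O)[C@@](C)(C/C=C(\C)CCC=C(C)C)C(O)=C(C(C)=O)C1=O | intermediate
12 | phloroglucinol (benzene-1,3,5-triol) | Oc1cc(O)cc(O)c1 | starting material
13 | hexanoyl chloride | CCCCCC(Cl)=O | starting material
14 | 1-(2,4,6-trihydroxyphenyl)hexan-1-one | CCCCCC(=O)c1c(O)cc(O)cc1O | intermediate
15 | 1-[2,6-dihydroxy-4-(methoxymethoxy)phenyl]hexan-1-one | CCCCCC(=O)c1c(O)cc(OCOC)cc1O | intermediate
16 | 3-methylbut-2-enal | CC(C)=CC=O | starting material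
17 | 2-hexanoyl-3-hydroxy-5-(methoxymethoxy)-6-(3-methylbut-2-en-1-ylidene)cyclohexa-2,4-dien-1-one | CCCCCC(=O)C1=C(O)C=C(OCOC)C(=CC=C(C)C)C1=O | intermediate
18 | 1-[7-hydroxy-5-(methoxymethoxy)-2,2-dimethyl-2H-chromen-8-yl]hexan-1-one | CCCCCC(=O)c1c(O)cc(OCOC)c2c1OC(C)(C)C=C2 | intermediate
19 | 1-(5,7-dihydroxy-2,2-dimethyl-2H-chromen-8-yl)hexan-1-one | CCCCCC(=O)c1c(O)cc(O)c2c1OC(C)(C)C=C2 | intermediate
20 | 1-[5,7-dihydroxy-2,2-dimethyl-6-(morpholin-4-ylmethyl)-2H-chromen-8-yl]hexan-1-one | CCCCCC(=O)c1c(O)c(CN3CCOCC3)c(O)c2c1OC(C)(C)C=C2 | intermediate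
21 | 8-hexanoyl-5-hydroxy-2,2-dimethyl-6-methylidene-2H-chromen-7(6H)-one | CCCCCC(=O)C1=C2OC(C)(C)C=CC2=C(O)C(=C)C1=O | intermediate
22 | CNP0319887.1, 1-{6-[((3R)-5-acetyl-2,4-dihydroxy-3-methyl-3-[(2E)-3,7-dimethylocta-2,6-dien-1-yl]-6-oxocyclohexa-1,4-dien-1-yl)methyl]-5,7-dihydroxy-2,2-dimethyl-2H-chromen-8-yl}hexan-1-one | CCCCCC(=O)c1c(O)c(CC2=C(O)[C@@](C)(C/C=C(\C)CCC=C(C)C)C(O)=C(C(C)=O)C2=O)c(O)c2c1OC(C)(C)C=C2 | target

## Step count and risk

Total step count: 12. Longest linear sequence: 7 steps (steps 1 to 6, then step 12); the chromene branch is 6 steps (steps 7 to 12).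

Steps most likely to fail:

1. Step 5. Three processes may defeat it. The acyl ammonium ion may reclose through oxygen faster than the proton shift, so that no carbocycle builds up. Facial selection may be poor because methyl and the geranyl methylene differ little in size. The product dienone may itself be opened by light and reclose without the catalyst, which would erode the enantiomeric purity. The fallback uses known chemistry, sets out from 3 and comes back at 11. Commercially available 1-(2,4,6-trihydroxy-3-methylphenyl)ethan-1-one F1 would be C-geranylated with 3 at its methyl-bearing ring carbon (NaOMe, MeOH, 0 °C; alkylative dearomatization). This should give racemic 2-acetyl-3,5-dihydroxy-4-methyl-4-[(2E)-3,7-dimethylocta-2,6-dien-1-yl]cyclohexa-2,5-dien-1-one F2, and preparative chromatography on a chiral stationary phase would then deliver the (R) enantiomer, which is 11. This replaces steps 1 to 6 by a racemic synthesis with resolution.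

2. Step 9. Condensation at the ring carbon flanked by OH and OMOM may be slow, the enal may oligomerize, and partial loss of the acetal would let the ring close through the para oxygen. The fallback sets out from 15 and comes back at 18. One of the two equivalent ortho hydroxyls would be alkylated (3-chloro-3-methylbut-1-yne, DBU, CuCl2 cat., MeCN, 0 °C) to give 1-{2-hydroxy-4-(methoxymethoxy)-6-[(2-methylbut-3-yn-2-yl)oxy]phenyl}hexan-1-one F3. Heating in xylene at 140 °C should cause aromatic Claisen rearrangement to the allenyl phenol 1-[2,6-dihydroxy-4-(methoxymethoxy)-3-(3-methylbuta-1,2-dien-1-yl)phenyl]hexan-1-one F4, a [1,5]-hydrogen shift to the oxatriene 17 and oxa-6π closure to 18. The regiochemistry is again fixed, because the ether oxygen has only one free ortho carbon.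

3. Step 12. The quinone methide may condense with itself, may be captured at an enol oxygen to give a cyclic ketal instead of the open C-alkylated product, or the chromene may isomerize by ring opening on prolonged heating. The fallback reverses the polarity; it sets out from 11 and comes back at 22. Treatment of 11 with dimethylmethylideneammonium iodide (CH2Cl2, 0 °C, NaHCO3 wash) would give the C1' Mannich base (4R)-2-acetyl-6-[(dimethylamino)methyl]-3,5-dihydroxy-4-methyl-4-[(2E)-3,7-dimethylocta-2,6-dien-1-yl]cyclohexa-2,5-dien-1-one F5. Warmed with 19 in dioxane, F5 should lose dimethylamine to the methylidene triketone 4-acetyl-5-hydroxy-6-methyl-2-methylidene-6-[(2E)-3,7-dimethylocta-2,6-dien-1-yl]cyclohex-4-ene-1,3-dione F6 (6S by the CIP rules, same spatial arrangement as in 11). C6 of 19, its only free aromatic carbon, would then add to F6 in a Friedel–Crafts-type conjugate addition to give 22.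

Further compounds
F1 | step 5 | 1-(2,4,6-trihydroxy-3-methylphenyl)ethan-1-one | CC(=O)c1c(O)cc(O)c(C)c1O
F2 | step 5 | racemic 2-acetyl-3,5-dihydroxy-4-methyl-4-[(2E)-3,7-dimethylocta-2,6-dien-1-yl]cyclohexa-2,5-dien-1-one | C1=C(O)C(C)(C/C=C(\C)CCC=C(C)C)C(O)=C(C(C)=O)C1=O
F3 | step 9 | 1-{2-hydroxy-4-(methoxymethoxy)-6-[(2-methylbut-3-yn-2-yl)oxy]phenyl}hexan-1-one | CCCCCC(=O)c1c(O)cc(OCOC)cc1OC(C)(C)C#C
F4 | step 9 | 1-[2,6-dihydroxy-4-(methoxymethoxy)-3-(3-methylbuta-1,2-dien-1-yl)phenyl]hexan-1-one | CCCCCC(=O)c1c(O)cc(OCOC)c(C=C=C(C)C)c1O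
F5 | step 12 | (4R)-2-acetyl-6-[(dimethylamino)methyl]-3,5-dihydroxy-4-methyl-4-[(2E)-3,7-dimethylocta-2,6-dien-1-yl]cyclohexa-2,5-dien-1-one | CN(C)CC1=C(O)[C@@](C)(C/C=C(\C)CCC=C(C)C)C(O)=C(C(C)=O)C1=O
F6 | step 12 | (6S)-4-acetyl-5-hydroxy-6-methyl-2-methylidene-6-[(2E)-3,7-dimethylocta-2,6-dien-1-yl]cyclohex-4-ene-1,3-dione | C=C1C(=O)[C@@](C)(C/C=C(\C)CCC=C(C)C)C(O)=C(C(C)=O)C1=O
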